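## Retrosynthetic overview

1. The target is reached by O-sulfation of the single aliphatic OH of the pentaol, with both catechols masked briefly as phenylboronates. The pentaol comes from BBr3 cleavage of the two guaiacol OMe groups of the coupled diarylmethane.
2. Key disconnection: the bond from the diarylmethane CH2 to the dibromocatechol ring (ring B). It is made by acid-triggered arylative opening of the C1–O2 bond of 8-bromo-6-methoxyisochroman-7-ol with 2,3-dibromo-6-methoxyphenol. This joins the halves, completes the Br3/O5 pattern and frees the alcohol that is later sulfated.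
3. Enabling feature: the target is a 4,4'-dioxygenated diphenylmethane. In ring A the oxygen next to the lone ring CH is para to the carbon bearing the CH2 (p-alkoxybenzyl cation / p-quinone methide relation). In ring B the oxygen next to Br is para to the carbon to be joined (para-directing phenol). The CH2CH2O chain is ortho to the CH2, so CH2 and chain oxygen can be tied as C1–O2 of a pyran ring.
4. Ring order: both benzene rings are bought. The temporary pyran ring is closed in step 2 (oxa-Pictet–Spengler) and opened in step 4. Two temporary 1,3,2-dioxaborole rings are closed in step 6 and opened in step 7.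
5. Fragments: homovanillyl alcohol and 5-bromo-2-methoxyphenol, each brominated ortho to its free OH.

Key step: step 4

Assumption: the target holds no stereocentre and no configurationally stable axis, so no enantiocontrol is needed; it is delivered as drawn, as the free hydrogen sulfate, by a final H+ ion exchange.

## Route

Step 1
Reactants: 1 homovanillyl alcohol (4-(2-hydroxyethyl)-2-methoxyphenol)
Product: 2 2-bromo-4-(2-hydroxyethyl)-6-methoxyphenol
Conditions: NBS (1.0 equiv, slow addition), i-Pr2NH (10 mol %), CH2Cl2, 0 °C to rt
Reagents that add atoms: N-bromosuccinimide, O=C1CCC(=O)N1Br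
Why: Amine-catalysed ortho-bromination of a phenol with NBS (electrophilic aromatic substitution): the free OH is the strongest director, its para position carries the side chain and one ortho position the OMe group, so bromine should enter at the one free ortho carbon, and the primary alcohol is inert under these ionic conditions.

Step 2
Reactants: 2 2-bromo-4-(2-hydroxyethyl)-6-methoxyphenol
Product: 4 8-bromo-6-methoxyisochroman-7-ol, via hemiformal 3 (not isolated)
Conditions: (CH2O)n (1.5 equiv), TFA/CH2Cl2 (1:3), rt to 40 °C
Reagents that add atoms: formaldehyde (as paraformaldehyde), C=O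
Why: Oxa-Pictet–Spengler cyclisation: hemiformal 3 ionises to the oxocarbenium ion, which closes the pyran ring (6-endo) at the ring carbon para to OMe, between side chain and bromine, the same site that takes the second electrophile in 5-bromovanillin-type arenes, whereas the other free carbon is ortho to OMe and shielded by its methyl group and every position ortho or para to the phenol OH is blocked.

Step 3
Reactants: 5 5-bromo-2-methoxyphenol
Product: 6 2,3-dibromo-6-methoxyphenol
Conditions: NBS (1.0 equiv, slow addition), i-Pr2NH (10 mol %), CH2Cl2, 0 °C to rt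
Reagents that add atoms: N-bromosuccinimide, O=C1CCC(=O)N1Br
Why: The same amine-catalysed ortho-bromination with NBS: hydrogen-bond-guided delivery of bromine by the amine catalyst should direct it to the single free carbon ortho to OH (next to the resident bromine) rather than to the para carbon, as is established for 2-substituted phenols such as guaiacol.

Step 4
Reactants: 4 8-bromo-6-methoxyisochroman-7-ol; 6 2,3-dibromo-6-methoxyphenol
Product: 8 2-[3-bromo-2-(2,3-dibromo-4-hydroxy-5-methoxybenzyl)-4-hydroxy-5-methoxyphenyl]ethanol, via ring-opened benzylic cation 7 (not isolated)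
Conditions: TfOH (10 mol %), 6 (2.0 equiv, excess recovered), HFIP (0.1 M), slow addition of 4, 40 °C, N2; NaHCO3 quench
Reagents that add atoms: none
Why: Proposed new method: TfOH in the strongly ionising and barely nucleophilic HFIP protonates O2 of 4, the C1–O2 bond ionises reversibly to the ring-opened cation 7, which the C6 methoxy group para to C8a stabilises as an O-methylated para-quinone methide, and irreversible attack of C4 of phenol 6 followed by rearomatisation gives 8, so that one operation without by-product makes the C–C bond, opens the temporary pyran ring, completes the tribromo pattern and frees the only aliphatic hydroxyl. The closest known reaction types are the acid cleavage of p-methoxybenzyl ethers in the presence of arene traps and the Friedel–Crafts benzylation of arenes with benzylic alcohols and ethers in HFIP; new is the use of the C1–O2 bond of a C1-unsubstituted isochroman as the benzyl donor. No ring is closed and no stereocentre is formed. The step needs site selectivity on 6, which the substrate secures: C4 is para to the free OH, the position para to OMe carries bromine, and C5 lies ortho to an OMe group whose methyl is turned towards it by the OH···OMe hydrogen bond. It also needs cross- over self-alkylation: the one free CH of ring A in 4 and 8 is of the same shielded ortho-to-OMe kind (the inert 3-position of a veratrole or guaiacol) and every position ortho or para to the C7 OH is substituted. Reclosure of 7 to 4, O-benzylation of the phenols and capture by HFIP are all reversible under the acid and should drain into the C-benzylated product.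

Step 5
Reactants: 8 2-[3-bromo-2-(2,3-dibromo-4-hydroxy-5-methoxybenzyl)-4-hydroxy-5-methoxyphenyl]ethanol
Product: 9 3-bromo-4-(2,3-dibromo-4,5-dihydroxybenzyl)-5-(2-hydroxyethyl)benzene-1,2-diol
Conditions: BBr3 (6 equiv), CH2Cl2, −78 °C to 0 °C, N2; ice-water quench
Reagents that add atoms: none
Why: Lewis-acid cleavage of aryl methyl ethers with BBr3: both OMe groups are of the guaiacol type, so the neighbouring aryloxyboron bromide assists and cleavage should be complete at or below 0 °C, where the primary alcohol is only held as a borate that hydrolysis returns, while aryl bromides and the diarylmethane are inert.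

Step 6
Reactants: 9 3-bromo-4-(2,3-dibromo-4,5-dihydroxybenzyl)-5-(2-hydroxyethyl)benzene-1,2-diol
Product: 10 bis(phenylboronate) of 9 (both catechols as 2-phenyl-1,3,2-benzodioxaboroles, primary OH free)
Conditions: PhB(OH)2 (2.05 equiv), THF/toluene, 4 Å MS, rt, then azeotropic evaporation, N2
Reagents that add atoms: phenylboronic acid, OB(O)c1ccccc1
Why: Condensation of catechols with an arylboronic acid to five-membered 1,3,2-benzodioxaboroles, which is strongly favoured for 1,2-diphenols and more so for acidic bromocatechols, whereas the lone primary alcohol cannot form a cyclic ester and stays free once water is removed.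

Step 7
Reactants: 10 bis(phenylboronate) of 9
Product: 12 2-[3-bromo-2-(2,3-dibromo-4,5-dihydroxybenzyl)-4,5-dihydroxyphenyl]ethyl hydrogen sulfate (target), via sulfated bis-boronate 11 (not isolated)
Conditions: SO3·pyridine (1.5 equiv), dry DMF, 0 °C to rt; then H2O/MeOH, rt; Et2O wash; Dowex 50WX8 (H+), 4 °C; lyophilisation
Reagents that add atoms: sulfur trioxide pyridine complex, O=S(=O)([O-])[n+]1ccccc1
Why: O-Sulfation of a primary alcohol with SO3·pyridine while the four phenolic oxygens are tied up in the boronates, after which water hydrolyses the labile benzodioxaboroles, extraction removes the boronic acid and the H+ resin exchanges pyridinium for a proton, conditions that a primary alkyl sulfate tolerates.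

## Compound list

1 | homovanillyl alcohol, 4-(2-hydroxyethyl)-2-methoxyphenol | COc1cc(CCO)ccc1O | starting material
2 | 2-bromo-4-(2-hydroxyethyl)-6-methoxyphenol | COc1cc(CCO)cc(Br)c1O | intermediate
3 | hemiformal of 2, 2-bromo-4-[2-(hydroxymethoxy)ethyl]-6-methoxyphenol (not isolated) | COc1cc(CCOCO)cc(Br)c1O | intermediate
4 | 8-bromo-6-methoxyisochroman-7-ol | COc1cc2CCOCc2c(Br)c1O | intermediate
5 | 5-bromo-2-methoxyphenol | COc1ccc(Br)cc1O | starting material
6 | 2,3-dibromo-6-methoxyphenol | COc1ccc(Br)c(Br)c1O | intermediate
7 | ring-opened benzylic cation, 2-bromo-3-hydroxy-6-(2-hydroxyethyl)-4-methoxybenzyl cation (not isolated) | OCCc1cc(OC)c(O)c(Br)c1[CH2+] | intermediate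
8 | 2-[3-bromo-2-(2,3-dibromo-4-hydroxy-5-methoxybenzyl)-4-hydroxy-5-methoxyphenyl]ethanol | OCCc1cc(OC)c(O)c(Br)c1Cc1cc(OC)c(O)c(Br)c1Br | intermediate
9 | 3-bromo-4-(2,3-dibromo-4,5-dihydroxybenzyl)-5-(2-hydroxyethyl)benzene-1,2-diol | OCCc1cc(O)c(O)c(Br)c1Cc1cc(O)c(O)c(Br)c1Br | intermediate
10 | bis(phenylboronate) of 9 | OCCc1cc2OB(c3ccccc3)Oc2c(Br)c1Cc1cc2OB(c3ccccc3)Oc2c(Br)c1Br | intermediate
11 | sulfated bis-boronate (pyridinium salt in the flask, written as the acid; not isolated) | O=S(=O)(O)OCCc1cc2OB(c3ccccc3)Oc2c(Br)c1Cc1cc2OB(c3ccccc3)Oc2c(Br)c1Br | intermediate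
12 | 2-[3-bromo-2-(2,3-dibromo-4,5-dihydroxybenzyl)-4,5-dihydroxyphenyl]ethyl hydrogen sulfate | O=S(=O)(O)OCCc1cc(O)c(O)c(Br)c1Cc1cc(O)c(O)c(Br)c1Br | target

## Step count and risks

Total step count: 7. Longest linear sequence: 6 (steps 1, 2, 4, 5, 6, 7).

**Step 4 (Proposed new method).**
- What may go wrong: the reversible ionisation of the isochroman may be drained too slowly by the twice-brominated phenol. The ether would then be recovered, or consumed by slow oligomerisation and transbenzylation.
- Fallback: it sets out from 4 and comes back at 8, and cuts the C1–O2 bond irreversibly before the coupling.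
- Acylative ether cleavage of 4 with acetyl chloride and catalytic ZnCl2 is known for isochroman itself. Chloride ends at the benzylic carbon, the acyl group at the chain oxygen, and the phenol is acetylated alongside. This should give 2-[4-acetoxy-3-bromo-2-(chloromethyl)-5-methoxyphenyl]ethyl acetate F1.
- Classical Friedel–Crafts benzylation of 6 with this benzylic chloride (ZnCl2, CH2Cl2) should give 2-[4-acetoxy-3-bromo-2-(2,3-dibromo-4-hydroxy-5-methoxybenzyl)-5-methoxyphenyl]ethyl acetate F2.
- K2CO3 in MeOH removes both acetates and gives 8.

**Step 7.**
- What may go wrong: loss of chemoselectivity. Exchange at boron or premature hydrolysis of the mask would expose phenolic oxygen to SO3 transfer, and over-sulfation would follow.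
- Fallback: it sets out from 9 and comes back at 12, and replaces the transient mask by isolable silyl ethers.
- Persilylation (TBSCl, imidazole, DMF) gives the penta-TBS ether of 9 F3.
- Mild acid (CSA, MeOH/CH2Cl2, 0 °C) cleaves only the primary alkyl silyl ether, since aryl TBS ethers are the more acid-stable. This gives the tetra-O-aryl-TBS alcohol F4.
- SO3·pyridine gives the tetra-TBS hydrogen sulfate F5.
- KF in MeOH removes the aryl silyl ethers, and H+ resin gives 12.

**Step 3.**
- What may go wrong: poor site selectivity. Bromination para to OH may compete with the wanted delivery to the more crowded ortho carbon next to the resident bromine.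
- Fallback: it sets out from 5 and comes back at 6, and uses directed ortho-metalation in place of electrophilic substitution.
- Carbamoylation (ClCONEt2, K2CO3, MeCN) gives 5-bromo-2-methoxyphenyl diethylcarbamate F6.
- LDA in THF at −78 °C removes the proton flanked by carbamate and bromine. A quench with 1,2-dibromotetrachloroethane gives 2,3-dibromo-6-methoxyphenyl diethylcarbamate F7.
- NaOH in aqueous EtOH at reflux, then acid, gives 6.

## Further compounds

F1 | step 4 | 2-[4-acetoxy-3-bromo-2-(chloromethyl)-5-methoxyphenyl]ethyl acetate | CC(=O)OCCc1cc(OC)c(OC(C)=O)c(Br)c1CCl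
F2 | step 4 | 2-[4-acetoxy-3-bromo-2-(2,3-dibromo-4-hydroxy-5-methoxybenzyl)-5-methoxyphenyl]ethyl acetate | CC(=O)OCCc1cc(OC)c(OC(C)=O)c(Br)c1Cc1cc(OC)c(O)c(Br)c1Br
F3 | step 7 | penta-TBS ether of 9 | CC(C)(C)[Si](C)(C)OCCc1cc(O[Si](C)(C)C(C)(C)C)c(O[Si](C)(C)C(C)(C)C)c(Br)c1Cc1cc(O[Si](C)(C)C(C)(C)C)c(O[Si](C)(C)C(C)(C)C)c(Br)c1Br
F4 | step 7 | tetra-O-aryl-TBS alcohol | OCCc1cc(O[Si](C)(C)C(C)(C)C)c(O[Si](C)(C)C(C)(C)C)c(Br)c1Cc1cc(O[Si](C)(C)C(C)(C)C)c(O[Si](C)(C)C(C)(C)C)c(Br)c1Br
F5 | step 7 | tetra-TBS hydrogen sulfate | O=S(=O)(O)OCCc1cc(O[Si](C)(C)C(C)(C)C)c(O[Si](C)(C)C(C)(C)C)c(Br)c1Cc1cc(O[Si](C)(C)C(C)(C)C)c(O[Si](C)(C)C(C)(C)C)c(Br)c1Br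
F6 | step 3 | 5-bromo-2-methoxyphenyl diethylcarbamate | CCN(CC)C(=O)Oc1cc(Br)ccc1OC
F7 | step 3 | 2,3-dibromo-6-methoxyphenyl diethylcarbamate | CCN(CC)C(=O)Oc1c(Br)c(Br)ccc1OC
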